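**The question.** A neighbour at the bench asks what more J buys in this flask, where J turns L into Z and D captures J as J.D, outside the working round.

L 0.071 M; J 7.1 µM; D 14 µM

    J + D ⇌ J.D (K1 = 2.0 × 10⁶ M⁻¹, k1 = 340 M⁻¹ s⁻¹)
    2 L → L2 (k2 = 0.013 M⁻¹ s⁻¹)
    L + J → Z + J, rate k3*[L]*[J]/(1 + ([L]/Km3) + ([Z]/Kp3)) (Km3 = 2.6 mM, Kp3 = 0.60 mM, k3 = 44000 M⁻¹ s⁻¹)

* apparent order in J when 50% of the L are converted (percent change of the rate of making Z for one percent more J charged)

**The puzzle.** Call the capture's equilibrium constant K. Then K times the D charged is 28.0, and D stands at twice the J, so at balance nearly all of J looks bound. Yet free J makes Z, and the L reach 50% conversion at 1.78 min.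

**The clock.** With k the forward capture constant, the time constant with D as charged is 3.50 min, longer than 1.78 min, so that balance lies ahead. J is the limiting reagent of the capture. Each J lost takes one D, so [D] − [J] stays at c_D − c_J, the difference of the charges. Leaving out the back step, the balance integrates to f = (c_D − c_J)/(c_D·exp(k(c_D − c_J)t) − c_J). At 1.78 min this gives 63.4%, the free share f, the part of the J charged not yet captured.

**My reckoning.** Suppose doubling J halves the time to 50% conversion, with L and Z the same there. The formula then gives a free share of 79.8%, so the rate grows by a factor 2.52, an order of 1.33.

**The forecast.** It gives 1.2, between 1 and 1.45, because “more J charged reaches that point sooner with more free enzyme left”. My figure is higher.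

**The result.** The simulation gives an order of 1.2, and the run with doubled J gives a factor 2.29 against my 2.52.

**What stands.** In this flask, the forward half-life of J by capture at 0.770 min is 2.7 min, longer than the 1.78 min taken to reach 50% conversion, and at that conversion 63.7% of the catalyst is free J against the reckoned 63.4%. Carried to 4.78 min, the formula puts 66.1% of the catalyst in J.D, and at that time the flask has 64.8% of it there.

(The constants used here are assumed, and the outcome is calculated.)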